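(All constants were chosen freely; the result is computed.)

Reckon this flask by how long E.X survives once Q shelters part of it.

    X ⇌ D, rate k1*([X] - [D]/K1) per volume of the first phase (K1 = 1.4, k1 = 0.0014 s⁻¹)
    E + X → E.X (k2 = 0.013 M⁻¹ s⁻¹)
    E.X ⇌ Q, rate k3*([E.X] - [Q]/K3) per volume of the first phase (K3 = 0.44, k3 = 0.034 s⁻¹)
    E.X → L (k4 = 0.0013 s⁻¹)
    X ⇌ Z (K5 = 0.69, k5 = 0.040 s⁻¹)

E 0.40 M; D 1.00 equiv; time 30 min; volume of the second phase over the first 2.0

- amounts and yields of E.X count Q too
- in the second phase: D, Q; everything else is in the first
- charges count per volume of the first phase; a concentration in a rate is the amount of a species over the volume of its own phase; every rate counts per litre of the first phase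
- run time (flask): 30 min

1. the E.X and Q together standing at 30 min, as a percentage of the E charged
2. the change that raises the amount of E.X and Q together at 30 min, in percent of the E charged most ("none" if none brings more than 2 percentage points) (midnight / spring / summer / none)
3. amount of E.X and Q together at 30 min, in percent of the E charged, after midnight

On a scale of powers of ten in time, X and Z relax into each other with a half-life of 0.118 min and E.X and Q with one of 0.159 min, both far faster than the capture of X by E, whose half-life as charged is 2.2 min, so each pair keeps its ratio throughout. D crosses over with a mean life of 33.3 min, much slower than X is captured, so X stays low: reckoned at opening D and E, crossing balances capture and return at 7.58 % of the charge, a level towards which X fills from zero. Step 4 halves first-phase E.X in 8.9 min, but the share held as Q lies out of its reach, which stretches the loss to 24.1 min, the pool life: one plus the volume ratio times K3, over k4, the mean time E.X and Q together last against step 4.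

The pool therefore tends to a balance level, the capture frequency times the pool life, which is 57.0 % of the charge at the opening values. This reckoning by hand scales that level by the D left at mid-run, 63.8 %, and by the filling factor over the run, 71.2 %, and arrives at 25.9 %. The pool life holds no k3, so summer should give little, and spring doubles the feed, while midnight lifts that reckoned balance of X to 12.5 %, which puts spring ahead.

The forecast gives 22.8 %, below the hand figure, with 28 % after midnight, and names spring: “Doubling D about doubles the driving force and the X pool”.

The flask gives 22.7 %, 28.1 % after midnight, and spring, which gains 15 percentage points, against 5.4 points for midnight and 0.047 points for summer.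

This flask's pool of 22.7 % owes part of its size to two things acting together, the falling back of Z to X, without which it is 3.37 %, and the time given, against ten times as long, which leaves 0.733 %. With the X and E standing at 30.0 min, the pool life puts the balance level at 26.1 %, and this flask holds 22.7 %, below it. The same flask left until 80 min has a balance level of 8.47 %, and its pool, still above that level, stands at 14.0 %.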